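**Retrosynthetic overview**
- The target is the quercetin skeleton plus four C–O bonds (3-O–Me, C6–OMe, C8–OMe, C2'–OMe). No C–C bond has to be made.
- Last and key disconnection: C2'–OMe. The ring B catechol is oxidised at an anode to its o-quinone, methanol adds 1,4, and the product is reduced (new on a flavone).
- C6–OMe and C8–OMe: double copper-catalysed Ullmann methoxylation of the 6,8-dibromide made with NBS.
- 3-O–Me: Williamson methylation, made selective by tying the catechol up as a diphenylmethylene ketal.
- Ring order: rings A, C and B come intact in quercetin. The only ring formed is the temporary dioxolane, closed in step 1 and opened in step 4.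

Assumption: the target SMILES has no stereocentre and no isolable axis, so the compound is achiral and no configuration has to be set.

**Step 1**
Reactants: 1 quercetin (3,5,7,3',4'-pentahydroxyflavone, dried)
Product: 2 2-(2,2-diphenyl-1,3-benzodioxol-5-yl)-3,5,7-trihydroxy-4H-chromen-4-one
Conditions: Ph2CCl2 (1.5 equiv), Ph2O, 175 °C, 30 min
Reagents that add atoms: dichlorodiphenylmethane, ClC(Cl)(c1ccccc1)c1ccccc1
Why: Ketalisation by double O-alkylation: only the ring B catechol can close a five-membered cyclic ketal on the diphenyl-stabilised cation, so the 3-, 5- and 7-OH stay free, and no stereocentre is formed.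

**Step 2**
Reactants: 2 quercetin 3',4'-O-diphenylmethylene ketal
Product: 3 2-(2,2-diphenyl-1,3-benzodioxol-5-yl)-5,7-dihydroxy-3-methoxy-4H-chromen-4-one
Conditions: MeI (1.05 equiv), K2CO3 (1.2 equiv), DMF, rt, 12 h, N2
Reagents that add atoms: methyl iodide, CI
Why: Williamson ether synthesis: with the acidic 4'-OH masked, the enolic 3-oxygen is the best nucleophile, because the 5-OH is hydrogen-bonded to C4=O and the 7-phenoxide is delocalised into the pyranone as a vinylogous carboxylate; no stereocentre is formed.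

**Step 3**
Reactants: 3 3-O-methyl ketal
Product: 4 6,8-dibromo-2-(2,2-diphenyl-1,3-benzodioxol-5-yl)-5,7-dihydroxy-3-methoxy-4H-chromen-4-one
Conditions: NBS (2.05 equiv), DMF, 0 °C to rt, dark
Reagents that add atoms: N-bromosuccinimide, O=C1CCC(=O)N1Br
Why: Electrophilic aromatic bromination: C6 and C8 each lie ortho/para to the free 5- and 7-hydroxyls, so they react far faster than ring B, which is an ether-only ring deactivated by the chromone; no stereocentre is formed.

**Step 4**
Reactants: 4 6,8-dibromo ketal
Product: 6 2-(3,4-dihydroxyphenyl)-5,7-dihydroxy-3,6,8-trimethoxy-4H-chromen-4-one, via 6,8-dimethoxy ketal 5 (not isolated)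
Conditions: NaOMe (25% in MeOH, 15 equiv), CuBr (0.5 equiv), DMF, 110 °C, N2; concentrate; then conc. HCl to pH 1, AcOH/H2O 4:1, reflux, N2
Reagents that add atoms: sodium methoxide, C[O-].[Na+]
Why: Ullmann-type ether synthesis, in which monovalent copper methoxide replaces both C–Br bonds of the 5,7-diphenoxide (an exchange established on 6,8-dibromo-5,7-dihydroxyflavone) while the base-stable ketal keeps the catechol off the copper, after which the work-up acid hydrolyses the ketal through its diphenyl-stabilised oxocarbenium ion, any opening and reclosure of ring C (Wessely-Moser) being degenerate because ring A is symmetric; no stereocentre is formed.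

**Step 5**
Reactants: 6 5,7,3',4'-tetrahydroxy-3,6,8-trimethoxyflavone
Product: 9 5,7,4',5'-tetrahydroxy-3,6,8,2'-tetramethoxyflavone, via ring B o-quinone 7 (not isolated), via methoxy-o-quinone 8 (not isolated)
Conditions: graphite-felt anode, Pt cathode, divided cell, +500 mV vs Ag/AgCl (about 100 mV past the first wave), NaOAc/AcOH (0.2 mol/L each), dry MeOH (5 mmol/L in 6), 0 °C, N2, 4 F/mol; then aq. Na2S2O4, 0 °C
Reagents that add atoms: methanol, CO
Why: Proposed new method: just past the first voltammetric wave only the ring B catechol loses two electrons and two protons to give o-quinone 7, since the ring A phenols are chelated or conjugated to C4=O and oxidise several hundred mV later; because the 3-oxygen is capped, 7 cannot tautomerise to the quinone methide that sends solvent to C2 in free flavonols, and because C6 and C8 are blocked ring A cannot couple as a carbon nucleophile, so acetate-assisted methanol adds 1,4 to the C4'=O enone at its only free beta carbon (C6' of 6, which is C2' of 9); the adduct re-aromatises to catechol 9, which is more electron-rich than 6 and is at once oxidised to the vinylogous-ester quinone 8, whose 1,4-acceptor positions are both filled (4 F/mol in total), and Na2S2O4 returns 8 to 9; the closest known reaction type is the anodic ECEC methoxylation of simple 4-substituted catechols (4-methyl, 4-tert-butyl) to 4-substituted 5-methoxy-o-benzoquinones, which has not been shown on a flavone ring B or beside an oxidisable polyoxygenated ring A; no stereocentre is formed.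

**Compound list**
1 | quercetin | O=c1c(O)c(-c2ccc(O)c(O)c2)oc2cc(O)cc(O)c12 | starting material
2 | 2-(2,2-diphenyl-1,3-benzodioxol-5-yl)-3,5,7-trihydroxy-4H-chromen-4-one | O=c1c(O)c(-c2ccc3OC(c4ccccc4)(c4ccccc4)Oc3c2)oc2cc(O)cc(O)c12 | intermediate
3 | 2-(2,2-diphenyl-1,3-benzodioxol-5-yl)-5,7-dihydroxy-3-methoxy-4H-chromen-4-one | COc1c(-c2ccc3OC(c4ccccc4)(c4ccccc4)Oc3c2)oc2cc(O)cc(O)c2c1=O | intermediate
4 | 6,8-dibromo-2-(2,2-diphenyl-1,3-benzodioxol-5-yl)-5,7-dihydroxy-3-methoxy-4H-chromen-4-one | COc1c(-c2ccc3OC(c4ccccc4)(c4ccccc4)Oc3c2)oc2c(Br)c(O)c(Br)c(O)c2c1=O | intermediate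
5 | 2-(2,2-diphenyl-1,3-benzodioxol-5-yl)-5,7-dihydroxy-3,6,8-trimethoxy-4H-chromen-4-one (not isolated) | COc1c(-c2ccc3OC(c4ccccc4)(c4ccccc4)Oc3c2)oc2c(OC)c(O)c(OC)c(O)c2c1=O | intermediate
6 | 2-(3,4-dihydroxyphenyl)-5,7-dihydroxy-3,6,8-trimethoxy-4H-chromen-4-one | COc1c(-c2ccc(O)c(O)c2)oc2c(OC)c(O)c(OC)c(O)c2c1=O | intermediate
7 | 4-(5,7-dihydroxy-3,6,8-trimethoxy-4-oxo-4H-chromen-2-yl)cyclohexa-3,5-diene-1,2-dione (not isolated) | COc1c(C2=CC(=O)C(=O)C=C2)oc2c(OC)c(O)c(OC)c(O)c2c1=O | intermediate
8 | 4-(5,7-dihydroxy-3,6,8-trimethoxy-4-oxo-4H-chromen-2-yl)-5-methoxycyclohexa-3,5-diene-1,2-dione (not isolated) | COC1=CC(=O)C(=O)C=C1c1oc2c(OC)c(O)c(OC)c(O)c2c(=O)c1OC | intermediate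
9 | 5,7,4',5'-tetrahydroxy-3,6,8,2'-tetramethoxyflavone | COc1cc(O)c(O)cc1-c1oc2c(OC)c(O)c(OC)c(O)c2c(=O)c1OC | target

**Totals**
Total step count: 5. Longest linear sequence: 5.

**Steps most likely to fail**

Step 5 (the proposed new step). The risks are methanol adding at C2' or C5' of 6 instead of C6', quinone oligomerisation, and erosion of ring A. The fallback sets out from 4 and comes back at 9, and it uses only halide displacement. Ring B of 4 is brominated once more (Br2, NaOAc, AcOH/CH2Cl2, rt). Bromine enters para to a ketal oxygen, as in piperonal, and gives the 6,8,6'-tribromo ketal F1. Threefold Ullmann methoxylation (NaOMe, CuBr, DMF/MeOH, 110 °C) gives the 3,6,8,2'-tetramethoxy ketal F2. AcOH/H2O at reflux then releases 9.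

Step 4. The risks are protodebromination and incomplete second exchange on the electron-rich diphenoxide. The fallback sets out from 4 and comes back at 6. It replaces copper and free phenoxide with palladium on a fully protected substrate. BnBr, K2CO3, DMF, 70 °C gives the 5,7-di-O-benzyl dibromide F3. Zerovalent-palladium C–O coupling with methanol (Pd2(dba)3, tBuBrettPhos, NaOtBu, MeOH, 1,4-dioxane, 60 °C) gives the 5,7-di-O-benzyl-6,8-dimethoxy ketal F4. H2, Pd/C, THF/MeOH removes both benzyl ethers and the diphenylmethylene ketal together and gives 6.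

Step 2. The risk is competing 7-O-methylation and 3,7-dimethylation. The fallback sets out from 2 and comes back at 4, with the order of halogenation and alkylation inverted. NBS (2.05 equiv), DMF, 0 °C gives the 6,8-dibromo triol ketal F5. Its 7-oxygen is flanked by two bromines and is a hindered, weak nucleophile. MeI (1.0 equiv), K2CO3 (2.1 equiv), DMF, rt then methylates only the 3-oxygen and gives 4.

**Further compounds**
F1 | step 5 | 6,8-dibromo-2-(6-bromo-2,2-diphenyl-1,3-benzodioxol-5-yl)-5,7-dihydroxy-3-methoxy-4H-chromen-4-one | COc1c(-c2cc3OC(c4ccccc4)(c4ccccc4)Oc3cc2Br)oc2c(Br)c(O)c(Br)c(O)c2c1=O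
F2 | step 5 | 5,7-dihydroxy-3,6,8-trimethoxy-2-(6-methoxy-2,2-diphenyl-1,3-benzodioxol-5-yl)-4H-chromen-4-one | COc1cc2OC(c3ccccc3)(c3ccccc3)Oc2cc1-c1oc2c(OC)c(O)c(OC)c(O)c2c(=O)c1OC
F3 | step 4 | 5,7-bis(benzyloxy)-6,8-dibromo-2-(2,2-diphenyl-1,3-benzodioxol-5-yl)-3-methoxy-4H-chromen-4-one | COc1c(-c2ccc3OC(c4ccccc4)(c4ccccc4)Oc3c2)oc2c(Br)c(OCc3ccccc3)c(Br)c(OCc3ccccc3)c2c1=O
F4 | step 4 | 5,7-bis(benzyloxy)-2-(2,2-diphenyl-1,3-benzodioxol-5-yl)-3,6,8-trimethoxy-4H-chromen-4-one | COc1c(-c2ccc3OC(c4ccccc4)(c4ccccc4)Oc3c2)oc2c(OC)c(OCc3ccccc3)c(OC)c(OCc3ccccc3)c2c1=O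
F5 | step 2 | 6,8-dibromo-2-(2,2-diphenyl-1,3-benzodioxol-5-yl)-3,5,7-trihydroxy-4H-chromen-4-one | O=c1c(O)c(-c2ccc3OC(c4ccccc4)(c4ccccc4)Oc3c2)oc2c(Br)c(O)c(Br)c(O)c12
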